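If I follow one molecule of starting material through these flasks, I can ask for its chance of ending as isomer of the product.

| setting | east | north | south-east | north-east | west | north-west |
|---|---|---|---|---|---|---|
| starting material | 0.50 M | 0.50 M | 0.50 M | 0.50 M | 0.50 M (fed, over 3.0 d) | 0.50 M (in portions, 2, over 3.0 d) |
| reagent | 0.475 M (fed, over 20 h) | 0.475 M | 0.475 M | 0.475 M (fed, over 3.0 d) | 0.475 M | 0.475 M |
| protic impurity | 0.0250 M | 0.0250 M | 0.0250 M | 0.0250 M | 0.0250 M | 0.0250 M |
| temperature | 80 °C | 80 °C |  |  | 80 °C | 80 °C |
| time | 5.0 d | 5.0 d | 5.0 d | 5.0 d | 5.0 d | 5.0 d |
| remark | all else is in the flask from the start; the feed brings no volume worth counting | everything together at the start | everything together at the start at 50 °C, warmed to 80 °C at 3.0 d | the addition at 50 °C, then warmed to 80 °C; the feed brings no volume worth counting | all else is in the flask from the start; the feed brings no volume worth counting | first portion at the start, last at 3.0 d |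

    starting material + reagent → target (k1 = 0.0028 M⁻¹ h⁻¹, Ea1 = 108 kJ mol⁻¹)
    starting material + protic impurity → quenched substrate (k2 = 1.2 M⁻¹ h⁻¹, Ea2 = 75.0 kJ mol⁻¹)
    target ⇌ isomer of the product (K3 = 1.2, k3 = 0.0052 h⁻¹, Ea3 = 127 kJ mol⁻¹, ΔH3 = −36.0 kJ mol⁻¹)
    starting material + reagent + target → 2 target (k4 = 0.88 M⁻² h⁻¹, Ea4 = 80.0 kJ mol⁻¹)
    (constants at 80 °C)

1. the flask that comes out highest in amount of isomer of the product, in percent of the starting material charged, or "all alike" when all lie within 1.5 percentage points (east / north / south-east / north-east / west / north-west / all alike)
2. isomer of the product at the end, in percent of the starting material charged, east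
3. isomer of the product at the end, in percent of the starting material charged, north
4. isomer of the product at the end, in percent of the starting material charged, south-east
5. isomer of the product at the end, in percent of the starting material charged, north-east
6. isomer of the product at the end, in percent of the starting material charged, west
7. isomer of the product at the end, in percent of the starting material charged, north-west

- all constants are for 80 °C and move with temperature by the activation energies and enthalpies

1. The fork. At 80 °C with everything in, protic impurity has a lifetime of 1.67 h against [starting material]. It takes 0.0250 M and leaves 0.475 M, so starting material and reagent stand level. At most 95.0% of the charge can reach target or isomer.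

2. The wait. Target speeds its own making, so [target] grows like compound interest at about 0.199 h⁻¹, from a seed of k1/k4. That rate holds at the start only, since [starting material] and [reagent] fall as target grows, so I integrate the growth with both falling: target reaches half of the possible amount after 29.9 h, and I count the molecule born then.

3. The clock. Target flips to isomer and back. The ageing time, one over the sum of the forward and back rate constants (the relaxation time), is 105 h. A molecule's chance of being isomer climbs with its age towards 54.5%, and the gap to that share shrinks as exp(−age/ageing time).

4. North, with everything together, gives an age of 90.1 h and so 29.9% of the charge as isomer. Later molecules are younger, so I take this and the figures below as high.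

5. Feeding the reagent (east). [Reagent] climbs from nothing during the 20 h, and the wait grows by 10.0 h. That gives 27.7%.

6. Holding cold (south-east). I let the wait begin at warming, 3.0 d in, which leaves an age of 18.1 h and 8.19%. For north-east my figure is the same.

7. Feeding the starting material (west). [Starting material] climbs slowly, so the wait stretches to 65.7 h, still inside the feed. That gives 20.9%. I leave north-west unreckoned.

8. The forecast names north: east 24.5%, north 27%, south-east 7.5%, north-east 6.5%, west 18%, north-west 17%. Its ground is that “the isomer mainly reflects how early the target forms”. For north, east, west and south-east it has the same order as mine, but my figures stand higher.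

9. The highest flask is north at 26.4%, with east 24.2%, south-east 8.12%, north-east 7.56%, west 17.3% and north-west 16.7%. North ends with 61.9% target beside 26.4% isomer, so 29.9% of the two is isomer. Through the ageing time of 105 h, that reads as a mean age of 83.4 h in north. South-east holds 0.563% target at 3.00 d and ends with 66.0% beside 8.12% isomer, which reads as a mean age of 23.5 h.

The numbers of this flask were drawn at random within sensible limits.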